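**Assumptions.** The input SMILES has no axial descriptor, so I target the (M)-atropisomer of the C5–C1′ axis. The opposite enantiomer of the catalyst gives (P). The axis is the only stereo-element in the molecule.

## Retrosynthetic overview
1. Target ← O-debenzylation and ester reduction ← ethyl isoquinoline-3-carboxylate carrying the tetra-ortho axis.
2. Key step: build the isoquinoline ring last. A chiral Cp^xRh(III) C–H annulation of a ketoxime acetate with ethyl propiolate acts on a configurationally labile tri-ortho biaryl. It converts this biaryl dynamically into the locked tetra-ortho atropisomer, so the ring formation sets the axis.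
3. The biaryl C–C bond is made without cross-coupling. A 2,4-dimethoxyaryl-cerium adds 1,2 to the C1 carbonyl of 5-O-methylplumbagin, and SnCl2 then aromatises the quinol. Plumbagin already contains the 2-Me, 4-O, 5-O naphthalene pattern.
4. Starting materials: 2′,4′-dimethoxyacetophenone and plumbagin.

## Route

**Step 1**
Reactants: 1, 2′,4′-dimethoxyacetophenone
Product: 2, 5′-bromo-2′,4′-dimethoxyacetophenone
Conditions: NBS, MeCN, 0 °C → rt
Reagents that add atoms: N-bromosuccinimide, O=C1CCC(=O)N1Br (Br)
Why: Electrophilic aromatic bromination goes to C5, which is para to one OMe and ortho to the other; C3 is blocked between the two OMe groups.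

**Step 2**
Reactants: 2
Product: 3, 2-(5-bromo-2,4-dimethoxyphenyl)-2-methyl-1,3-dioxolane
Conditions: ethylene glycol, TsOH (cat.), PhMe, Dean–Stark reflux; Et3N quench
Reagents that add atoms: ethylene glycol, OCCO
Why: Ketalisation masks the ketone so that the aryl bromide can be lithiated.

**Step 3**
Reactants: 4, plumbagin (5-hydroxy-2-methyl-1,4-naphthoquinone)
Product: 5, 5-methoxy-2-methyl-1,4-naphthoquinone
Conditions: MeI, Ag2O, CHCl3, rt
Reagents that add atoms: methyl iodide, CI
Why: O-Methylation of the chelated peri-phenol, which also deactivates the C4 carbonyl by vinylogous-ester donation.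

**Step 4**
Reactants: 3 (aryl bromide), 5 (quinone)
Product: 6, (±)-4-aryl-4-hydroxy-8-methoxy-3-methylnaphthalen-1(4H)-one (a para-quinol). The aryl group is 2,4-dimethoxy-5-(2-methyl-1,3-dioxolan-2-yl)phenyl.
Conditions: 3, n-BuLi, THF, −78 °C; then CeCl3; then 5, −78 → −40 °C; NH4Cl work-up
Reagents that add atoms: none
Why: Br/Li exchange followed by transmetalation to Ce gives a hard, non-basic nucleophile. It adds 1,2 to the more electrophilic C1 carbonyl next to the small Me group. The C4 carbonyl is deactivated by the peri-OMe and shielded by it. The new quaternary carbinol stereocentre is racemic and is destroyed in the next step.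

**Step 5**
Reactants: 6
Product: 7, 1-[5-(4-hydroxy-5-methoxy-2-methylnaphthalen-1-yl)-2,4-dimethoxyphenyl]ethan-1-one
Conditions: SnCl2·2H2O, THF, 2 M HCl, 0 °C → rt
Reagents that add atoms: water, O (the ketal hydrolysis supplies the ketone oxygen)
Why: Reductive aromatisation of the para-quinol by Sn(II) (Kita-type) sets the C1′–aryl bond and the 4′-OH. The same acid removes the ketal. The biaryl is tri-ortho-substituted and so configurationally labile; it is racemic at this stage.

**Step 6**
Reactants: 7
Product: 8, the 4′-O-benzyl ether of 7
Conditions: BnBr, K2CO3, acetone, reflux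
Reagents that add atoms: benzyl bromide, BrCc1ccccc1
Why: Williamson O-benzylation protects the naphthol for the Rh(III) step; the ketone is untouched.

**Step 7**
Reactants: 8
Product: 9, the (E)-ketoxime of 8
Conditions: NH2OH·HCl, NaOAc, EtOH/H2O, reflux
Reagents that add atoms: hydroxylamine, NO
Why: Condensation of the ketone with hydroxylamine to the oxime; the (E)-isomer has the N lone pair syn to the aryl ring, as needed for directing C–H activation.

**Step 8**
Reactants: 9
Product: 10, the O-acetyl ketoxime
Conditions: Ac2O, Et3N, DMAP (cat.), CH2Cl2, 0 °C → rt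
Reagents that add atoms: acetic anhydride, CC(=O)OC(C)=O
Why: The O-acetyl group makes the N–O bond an internal oxidant for the annulation.

**Step 9**
Reactants: 10, 11 (ethyl propiolate, C#CC(=O)OCC)
Product: 12, ethyl (M)-5-[4-(benzyloxy)-5-methoxy-2-methylnaphthalen-1-yl]-6,8-dimethoxy-1-methylisoquinoline-3-carboxylate
Conditions: 11 (2 equiv), chiral binaphthyl-derived [Cp^xRhI2]2 (5 mol %), AgSbF6 (20 mol %), NaOAc (30 mol %), TFE, 70 °C, 24 h
Reagents that add atoms: none
Why: Proposed new method: the closest known chemistry is Rh(III) isoquinoline synthesis from O-acyl ketoximes and alkynes (N–O as internal oxidant) together with chiral-Cp^xRh atroposelective C–H functionalisation. The only free ortho C–H (the future C4a–H) lies next to the biaryl axis. Oxime-directed CMD metalation at this C–H is enantio-determining, with Curtin–Hammett selection of one rotamer. The tri-ortho substrate is assumed to racemise at 70 °C (ΔG‡ ≈ 24–26 kcal/mol). The annulated product is tetra-ortho and locked. Aryl–Rh adds across the alkyne with aryl going to the terminal CH and Rh to the ester-bearing carbon. C–N bond formation and N–O cleavage release AcOH and give the 3-CO2Et, 4-H isoquinoline.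

**Step 10**
Reactants: 12
Product: 13, (M)-[5-(4-benzyloxy-5-methoxy-2-methylnaphthalen-1-yl)-6,8-dimethoxy-1-methylisoquinolin-3-yl]methanol
Conditions: NaBH4, EtOH/THF, 0 → 50 °C
Reagents that add atoms: none (hydride adds H only)
Why: The 3-ester next to the ring nitrogen is activated like a picolinate and is reduced to the primary alcohol by borohydride. The tetra-ortho axis is not affected.

**Step 11**
Reactants: 13
Product: 14, Ancistrobenomine A, (M)-atropisomer
Conditions: H2 (1 atm), 10 % Pd/C, EtOH/EtOAc, rt
Reagents that add atoms: none (H2 adds H only)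
Why: Hydrogenolysis removes only the benzyl ether. The heteroarene, the OMe groups and the CH2OH survive, and the locked axis is retained.

## Compound list
1 | 2′,4′-dimethoxyacetophenone | CC(=O)c1ccc(OC)cc1OC | starting material
2 | 5′-bromo-2′,4′-dimethoxyacetophenone | CC(=O)c1cc(Br)c(OC)cc1OC | intermediate
3 | 2-(5-bromo-2,4-dimethoxyphenyl)-2-methyl-1,3-dioxolane | CC1(OCCO1)c1cc(Br)c(OC)cc1OC | intermediate
4 | plumbagin | CC1=CC(=O)c2c(O)cccc2C1=O | starting material
5 | 5-methoxy-2-methyl-1,4-naphthoquinone | CC1=CC(=O)c2c(OC)cccc2C1=O | intermediate
6 | (±)-quinol adduct | O=C1C=C(C)C(O)(c2cc(C3(C)OCCO3)c(OC)cc2OC)c2cccc(OC)c21 | intermediate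
7 | biaryl ketone naphthol (axis labile, racemic) | CC(=O)c1cc(-c2c(C)cc(O)c3c(OC)cccc23)c(OC)cc1OC | intermediate
8 | 4′-O-benzyl biaryl ketone | CC(=O)c1cc(-c2c(C)cc(OCc4ccccc4)c3c(OC)cccc23)c(OC)cc1OC | intermediate
9 | (E)-ketoxime | CC(=NO)c1cc(-c2c(C)cc(OCc4ccccc4)c3c(OC)cccc23)c(OC)cc1OC | intermediate
10 | O-acetyl ketoxime | CC(=NOC(C)=O)c1cc(-c2c(C)cc(OCc4ccccc4)c3c(OC)cccc23)c(OC)cc1OC | intermediate
11 | ethyl propiolate | C#CC(=O)OCC | starting material
12 | ethyl isoquinoline-3-carboxylate, (M)-axis | CCOC(=O)c1cc2c(-c3c(C)cc(OCc4ccccc4)c4c(OC)cccc34)c(OC)cc(OC)c2c(C)n1 | intermediate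
13 | 3-hydroxymethyl O-benzyl compound, (M)-axis | OCc1cc2c(-c3c(C)cc(OCc4ccccc4)c4c(OC)cccc34)c(OC)cc(OC)c2c(C)n1 | intermediate
14 | Ancistrobenomine A, (M)-axis (SMILES has no axial descriptor) | COc1cc(OC)c2c(C)nc(CO)cc2c1-c1c(C)cc(O)c2c(OC)cccc12 | target

**Total step count:** 11 steps (10 in the longest linear sequence, from 1).
**Longest linear sequence:** 1 → 2 → 3 → 6 → 7 → 8 → 9 → 10 → 12 → 13 → 14.

## Three steps most likely to fail
1. **Step 9.** Problems could be hindered metalation next to the naphthyl group, poor reactivity of a terminal propiolate, or a tri-ortho axis that does not racemise fast enough for dynamic resolution (low ee). Fallback: run the annulation with achiral Cp*Rh to give racemic 12, then obtain the (M)-atropisomer by preparative chiral-phase HPLC. This switches from asymmetric catalysis to resolution.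
2. **Step 4.** The organocerium may attack the wrong carbonyl, add in Michael fashion, or reduce the quinone by electron transfer. Fallback: mask the C4 carbonyl as its dimethyl ketal, so that addition can only occur at C1, and then aromatise under Step 5 conditions. A 4′-OMe then has to be cleaved selectively at the end. This changes the substrate rather than the conditions.
3. **Step 5.** Acid can trigger quinol-to-hydroquinone aryl migration instead of reduction. Fallback: abandon the quinol route. Reduce 5 to the hydroquinone, make the 1-naphthyl triflate selectively, and couple it with the arylboronate derived from 3 (Suzuki–Miyaura) to give racemic 7. The remaining steps are unchanged.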